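## Retrosynthetic overview

- **Feature:** pinane C2 and ring-A carbon Ca are adjacent quaternary spiro carbons. Ca lies between both carbonyls of ring A (the methoxycyclohexenedione). C2 carries ring-B methylene Cd on the face turned away from the C6 CMe2 bridge.
- **Endgame:** isopropyl ⇐ isopropenyl (hydrogenation). Ring B ⇐ oxidative 5-exo radical closure Ca–Cb onto a homoprenyl alkene. OMe ⇐ O-methylation of the ring-A triketone.
- **Key disconnection:** Cd–C2, Ca–C(=O) and C(Me)–C(=O) are cut together. This gives the nopinone-derived enoate, a homoprenyl Grignard/copper reagent and 2,2-dimethyl-3-oxopentanoyl chloride.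
- **Fragments:** the enoate comes from (+)-β-pinene (ozonolysis, Horner–Wadsworth–Emmons). The acyl chloride comes from benzyl isobutyrate and propionyl chloride (acylation, hydrogenolysis, chlorination).
- **Ring order:** pinane bicycle (bought) → ring A (step 7) → ring B (step 9).

Key step: step 7

Remark: pinane numbering is used (C1–C7, C6 = CMe2 bridge), with Ca = ring-A spiro carbon, Cb = CH(iPr), Cc and Cd = ring-B methylenes (Cd on C2); (+)-β-pinene is taken as purchasable in enantiopure form, and enolisable ring-A compounds are drawn as one tautomer.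

## Route

Step 1
Reactants: 1 (1R,5R)-(+)-β-pinene
Product: 3 (1S,5R)-(−)-nopinone (6,6-dimethylbicyclo[3.1.1]heptan-2-one), via spiro ozonide 2 (not isolated)
Conditions: O3, CH2Cl2, −78 °C; then Me2S, −78 °C to rt
Reagents that add atoms: ozone, [O-][O+]=O
Why: Ozonolysis of the only C=C bond with reductive cleavage of the ozonide should give the ketone, and both bridgehead stereocentres stay untouched because C1 cannot enolise without forming a bridgehead alkene.

Step 2
Reactants: 3 (−)-nopinone; 4 trimethyl phosphonoacetate
Product: 6 methyl (2E)-[(1S,5R)-6,6-dimethylbicyclo[3.1.1]heptan-2-ylidene]acetate, via sodium phosphonate 5 (not isolated)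
Conditions: 4 (1.5 equiv), NaH (1.5 equiv), THF, 0 °C; then 3, reflux
Reagents that add atoms: none
Why: In this Horner–Wadsworth–Emmons olefination the small stabilised phosphonate anion should reach the hindered ketone at reflux; the E isomer (ester turned away from bridgehead C1) should dominate, and no separation is needed because both alkene isomers lead to the same product in step 7.

Step 3
Reactants: 7 5-bromo-2-methylpent-2-ene
Product: 8 4-methylpent-3-enylmagnesium bromide (titrated THF solution)
Conditions: Mg turnings (1.2 equiv), I2 (crystal), THF, rt to 40 °C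
Reagents that add atoms: magnesium, [Mg]
Why: This is Grignard formation from a primary homoallylic bromide, and closure to the cyclopropyl(dimethyl)carbinyl isomer would give a tertiary organomagnesium, so the open form should prevail.

Step 4
Reactants: 9 benzyl isobutyrate; 10 propionyl chloride
Product: 12 benzyl 2,2-dimethyl-3-oxopentanoate, via lithium enolate 11 (not isolated)
Conditions: LiN(iPr)2 (commercial solution, 1.05 equiv), THF, −78 °C; then 10 (1.1 equiv), −78 to 0 °C
Reagents that add atoms: none
Why: Claisen-type C-acylation of a fully substituted lithium ester enolate by an acid chloride gives a product with no hydrogen between its carbonyls, so no enolate is lost to proton exchange; the benzyl ester is chosen because hydroxide cleavage of an α,α-dimethyl β-keto methyl ester invites retro-Claisen fission.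

Step 5
Reactants: 12 benzyl 2,2-dimethyl-3-oxopentanoate
Product: 13 2,2-dimethyl-3-oxopentanoic acid
Conditions: H2 (1 atm), Pd/C (10 wt %), EtOAc, rt
Reagents that add atoms: none
Why: Hydrogenolysis of the benzyl ester runs neutral and at room temperature, so the β-keto acid should be freed without decarboxylation or retro-Claisen cleavage.

Step 6
Reactants: 13 2,2-dimethyl-3-oxopentanoic acid
Product: 14 2,2-dimethyl-3-oxopentanoyl chloride (used crude and fresh)
Conditions: (COCl)2 (1.3 equiv), DMF (cat.), CH2Cl2, 0 °C to rt; evaporate below rt
Reagents that add atoms: oxalyl chloride, O=C(Cl)C(=O)Cl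
Why: Acid chloride formation through the Vilsmeier-type chloroiminium catalyst works at or below room temperature, and the quaternary α-carbon rules out ketene or acylketene formation.

Step 7
Reactants: 6 enoate; 8 4-methylpent-3-enylmagnesium bromide; 14 2,2-dimethyl-3-oxopentanoyl chloride
Product: 18 ring-A triketone drawn as its dienol (3,5-dihydroxy-4,6,6-trimethyl-2-R-cyclohexa-2,4-dien-1-one; R = 6,6-dimethyl-2-(4-methylpent-3-enyl)bicyclo[3.1.1]heptan-2-yl; chain anti and ring A syn to the C6 bridge), via silyl ketene acetal 15 (not isolated), via lithium ester enolate 16 (not isolated), via diketo ester 17 (not isolated)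
Conditions: 8 (1.6 equiv), CuBr·SMe2 (20 mol %), Me3SiCl (3 equiv), THF, −40 to 0 °C; evaporate, pentane, filter off Mg and Cu salts under Ar, evaporate; MeLi (1.05 equiv), THF, −20 °C; cannulate into 14 (1.3 equiv), THF, −78 °C; LiN(iPr)2 (3 equiv), −78 °C to rt; 1 M HCl
Reagents that add atoms: none
Why: Proposed new method: each stage has precedent (Me3SiCl-accelerated copper-catalysed 1,4-addition of Grignard reagents to β,β-disubstituted enoates, C-acylation of lithium ester enolates by acid chlorides, Dieckmann-type Claisen closure), but stringing them into one unbroken three-component ring synthesis is untested, the closest known reaction type being tandem conjugate addition–enolate trapping. The homoprenylcopper species made from 8 complexes the enoate and transfers Cd to C2 while Me3SiCl captures the adduct as 15; the magnesium and copper halides, which would intercept MeLi by transmetalation, are then filtered off, MeLi attacks silicon to free 16, and 16 is acylated on Ca by 14 to give 17. LiN(iPr)2 next takes a proton from the exposed ethyl-ketone CH2 rather than the buried Ca–H, and that enolate closes ring A on the methyl ester by a 6-(enolexo)-exo-trig Claisen attack, which deprotonation of the triketone makes irreversible. C2 is the only stereocentre that lasts (Ca in 17 is erased by enolisation) and it is set by the bicycle: the methyl group of the C6 bridge that hangs over C2 closes one face of the exocyclic alkene, so Cd arrives from the C7 side and Ca is pushed syn to the bridge, whichever alkene isomer of 6 reacts. The step needs 1,4- over 1,2-addition (copper plus Me3SiCl), C- over O-acylation and over proton transfer (lithium counter-ion in THF free of polar additives, inverse addition at −78 °C, no acidic hydrogen between the carbonyls of 14), and C- over O-closure (an enol lactone would be reopened by the LiOMe set free, whereas the triketone is stored as its enolate).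

Step 8
Reactants: 18 ring-A triketone
Product: 19 5-methoxy-4,6,6-trimethyl-2-R-cyclohex-4-ene-1,3-dione (R as in 18; Ca–H epimerisable)
Conditions: Me3SiCHN2 (1.1 equiv), toluene/MeOH 4:1, 0 °C
Reagents that add atoms: trimethylsilyldiazomethane, C[Si](C)(C)C=[N+]=[N-]
Why: This is O-methylation of a vinylogous acid by a diazoalkane under neutral conditions, which avoids C-methylation; the tert-alkyl group keeps Ca sp3 and screens the two oxygens beside it, so the methyl group should go to the remote oxygen between CMe2 and C(Me).

Step 9
Reactants: 19 methyl enol ether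
Product: 20 isopropenyl dispiro compound (ring A spiro at Ca to cyclopentane ring B; ring B spiro at pinane C2; isopropenyl on Cb cis to the enone carbonyl and trans to bridgehead C1; Ca R; Cb R; C2 R; C1 S; C5 R)
Conditions: Mn(OAc)3·2H2O (2.2 equiv), Cu(OAc)2·H2O (1.0 equiv), degassed AcOH, 60 °C
Reagents that add atoms: none
Why: In this Mn(OAc)3-mediated oxidative free-radical cyclisation the β-diketone enolate bound to trivalent manganese gives the Ca radical, which closes ring B 5-exo-trig on the trisubstituted alkene, and Cu(OAc)2 (divalent copper, re-formed by Mn(OAc)3) turns the tertiary radical into the isopropenyl group by loss of a methyl hydrogen; in the chair-like transition state the Me2C= terminus should point away from bridgehead C1 (the bulkier arm on C2) and lie over the flat C(=O)–C(Me)= half of ring A rather than against a methyl of the ring-A CMe2, which sets Cb and Ca as in the target.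

Step 10
Reactants: 20 isopropenyl dispiro compound
Product: 21 target CNP0307059.1 (as 20 with isopropyl on Cb; Ca R; Cb R; C2 R; C1 S; C5 R)
Conditions: H2 (1 atm), Pd/C (10 wt %), EtOAc, rt
Reagents that add atoms: none
Why: Catalytic hydrogenation should pick the 1,1-disubstituted alkene, since the tetrasubstituted push–pull alkene of ring A and the two flanked ketones are inert at 1 atm, and no stereocentre is made or touched.

## Compound list

1 | (1R,5R)-(+)-β-pinene | C=C1CC[C@@H]2C[C@H]1C2(C)C | starting material
2 | spiro ozonide (1,2,4-trioxolane on pinane C2, epimers at C2) | C1OOC2(O1)CC[C@@H]3C[C@H]2C3(C)C | intermediate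
3 | (1S,5R)-(−)-nopinone | O=C1CC[C@@H]2C[C@H]1C2(C)C | intermediate
4 | trimethyl phosphonoacetate | COC(=O)CP(=O)(OC)OC | starting material
5 | sodium salt of trimethyl phosphonoacetate | [Na+].COC(=O)[CH-]P(=O)(OC)OC | intermediate
6 | methyl (2E)-[(1S,5R)-6,6-dimethylbicyclo[3.1.1]heptan-2-ylidene]acetate | COC(=O)/C=C1\CC[C@@H]2C[C@H]1C2(C)C | intermediate
7 | 5-bromo-2-methylpent-2-ene | CC(C)=CCCBr | starting material
8 | 4-methylpent-3-enylmagnesium bromide | CC(C)=CCC[Mg]Br | intermediate
9 | benzyl isobutyrate | CC(C)C(=O)OCc1ccccc1 | starting material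
10 | propionyl chloride | CCC(Cl)=O | starting material
11 | lithium enolate of benzyl isobutyrate | [Li+].CC(C)=C([O-])OCc1ccccc1 | intermediate
12 | benzyl 2,2-dimethyl-3-oxopentanoate | CCC(=O)C(C)(C)C(=O)OCc1ccccc1 | intermediate
13 | 2,2-dimethyl-3-oxopentanoic acid | CCC(=O)C(C)(C)C(O)=O | intermediate
14 | 2,2-dimethyl-3-oxopentanoyl chloride | CCC(=O)C(C)(C)C(Cl)=O | intermediate
15 | methyl trimethylsilyl ketene acetal of the 1,4-adduct (C2 quaternary, homoprenyl chain anti to the C6 bridge, E/Z mixture) | COC(O[Si](C)(C)C)=C[C@@]1(CCC=C(C)C)CC[C@@H]2C[C@H]1C2(C)C | intermediate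
16 | lithium ester enolate of the 1,4-adduct | [Li+].COC([O-])=C[C@@]1(CCC=C(C)C)CC[C@@H]2C[C@H]1C2(C)C | intermediate
17 | methyl 4,4-dimethyl-3,5-dioxo-2-R-heptanoate (R as in 18, epimers at Ca) | COC(=O)C(C(=O)C(C)(C)C(=O)CC)[C@@]1(CCC=C(C)C)CC[C@@H]2C[C@H]1C2(C)C | intermediate
18 | ring-A triketone, dienol form, on quaternary C2 bearing the homoprenyl chain | OC1=C(C)C(O)=C(C(=O)C1(C)C)[C@@]2(CCC=C(C)C)CC[C@@H]3C[C@H]2C3(C)C | intermediate
19 | 5-methoxy-4,6,6-trimethyl-2-R-cyclohex-4-ene-1,3-dione | COC1=C(C)C(=O)C(C(=O)C1(C)C)[C@@]2(CCC=C(C)C)CC[C@@H]3C[C@H]2C3(C)C | intermediate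
20 | isopropenyl dispiro compound | COC1=C(C)C(=O)[C@@]2(C(=O)C1(C)C)[C@@H](C(C)=C)CC[C@@]21CC[C@@H]2C[C@H]1C2(C)C | intermediate
21 | CNP0307059.1 | COC1=C(C)C(=O)[C@@]2(C(=O)C1(C)C)[C@@H](C(C)C)CC[C@@]21CC[C@@H]2C[C@H]1C2(C)C | target

## Step count

- Total step count: 10
- Longest linear sequence: 7 steps (9 → 21 through steps 4, 5, 6, 7, 8, 9, 10)

## Steps most likely to fail

**Step 7.**
- **What may go wrong:** the bimolecular union of the neopentyl-type enolate 16 with the pivaloyl-like chloride 14 may lose out to O-acylation. It may also lose out to proton transfer from the ketone CH2 of 14. Any stage that stalls spoils the whole telescoped sequence.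
- **Fallback (from 6 and 8, back at 18):** the two carbonyl bonds are made in the reverse order, all by known reactions, so that the crowded Ca–C(=O) bond forms inside a ring closure.
- The same copper-catalysed addition is quenched with aqueous NH4Cl and dilute acid. This hydrolyses 15 to the isolated ester methyl [6,6-dimethyl-2-(4-methylpent-3-enyl)bicyclo[3.1.1]heptan-2-yl]acetate F1.
- LiOH in aqueous THF/MeOH at reflux gives the corresponding acetic acid F2. (COCl)2 with catalytic DMF gives the acetyl chloride F3, whose carbonyl is only β-branched.
- Keto ester 12 is deprotonated at its ethyl group with LiN(iPr)2 to the lithium ketone enolate F4. Two equivalents are used, since the diketone formed is the stronger acid.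
- F4 is C-acylated by F3 to benzyl 2,2,4-trimethyl-3,5-dioxo-6-R-hexanoate F5, which makes C(Me)–C(=O) first.
- LiN(iPr)2 (3 equiv) then forms the 1,3-diketone dianion. Its terminal carbanion Ca attacks the benzyl ester (6-exo-trig Claisen closure) to give 18.

**Step 9.**
- **What may go wrong:** enolisation and oxidation of the buried Ca–H may be slow. Facial selectivity at Ca and Cb may be poor. The tertiary radical may be over-oxidised to a cation that is then captured by acetate or by a ring-A oxygen.
- **Fallback (from 19, back at 20):** an ionic ring-B closure by Tsuji–Trost allylation.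
- SeO2 (cat.) with t-BuOOH in CH2Cl2 oxidises the E methyl group of the homoprenyl alkene to the (E)-allylic alcohol F6. ClCO2Me/pyridine converts it into the allylic methyl carbonate F7.
- Pd(PPh3)4 (zerovalent palladium) in THF at 60 °C ionises F7 to the π-allyl complex. The methoxide released removes Ca–H.
- Ca then attacks the inner allyl terminus Cb, forming a five- rather than a seven-membered ring, and gives 20 directly.
- A chiral diphosphine on palladium would add reagent control over the face of Cb, which the radical closure lacks.

**Step 8.**
- **What may go wrong:** site selectivity between the two oxygens of the vinylogous acid may be poor, or a second methylation may occur.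
- **Fallback (from 18, back at 20, bypassing 19):** methylation is postponed until Ca is quaternary, and the C(Me) carbon is blocked in the meantime.
- N-Chlorosuccinimide in CH2Cl2 chlorinates the only open nucleophilic carbon to give the 4-chloro-4-methyl trione F8.
- Mn(OAc)3/Cu(OAc)2 in AcOH closes ring B at Ca, the sole enolisable site left, to give the chlorinated dispiro trione F9.
- Zn in AcOH removes chlorine to give the dispiro triketone F10.
- Me3SiCHN2 then methylates the oxygen beside CMe2, because the other oxygen now lies next to the spiro carbon and under the isopropenyl group. This gives 20.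
- The price is that ring A has no flat half during the radical closure. Control at Ca is therefore weaker, and Ca epimers may have to be separated.

## Further compounds

F1 | step 7 | methyl [6,6-dimethyl-2-(4-methylpent-3-enyl)bicyclo[3.1.1]heptan-2-yl]acetate (chain anti to the C6 bridge) | COC(=O)C[C@@]1(CCC=C(C)C)CC[C@@H]2C[C@H]1C2(C)C
F2 | step 7 | [6,6-dimethyl-2-(4-methylpent-3-enyl)bicyclo[3.1.1]heptan-2-yl]acetic acid | OC(=O)C[C@@]1(CCC=C(C)C)CC[C@@H]2C[C@H]1C2(C)C
F3 | step 7 | [6,6-dimethyl-2-(4-methylpent-3-enyl)bicyclo[3.1.1]heptan-2-yl]acetyl chloride | ClC(=O)C[C@@]1(CCC=C(C)C)CC[C@@H]2C[C@H]1C2(C)C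
F4 | step 7 | lithium ketone enolate of benzyl 2,2-dimethyl-3-oxopentanoate | [Li+].CC=C([O-])C(C)(C)C(=O)OCc1ccccc1
F5 | step 7 | benzyl 2,2,4-trimethyl-3,5-dioxo-6-R-hexanoate (R as in 18) | O=C(OCc1ccccc1)C(C)(C)C(=O)C(C)C(=O)C[C@@]1(CCC=C(C)C)CC[C@@H]2C[C@H]1C2(C)C
F6 | step 9 | (E)-allylic alcohol of 19 | COC1=C(C)C(=O)C(C(=O)C1(C)C)[C@@]2(CC/C=C(C)/CO)CC[C@@H]3C[C@H]2C3(C)C
F7 | step 9 | allylic methyl carbonate of F6 | COC1=C(C)C(=O)C(C(=O)C1(C)C)[C@@]2(CC/C=C(C)/COC(=O)OC)CC[C@@H]3C[C@H]2C3(C)C
F8 | step 8 | 4-chloro-4-methyl trione (epimers at C–Cl and Ca) | CC1(Cl)C(=O)C(C(=O)C(C)(C)C1=O)[C@@]2(CCC=C(C)C)CC[C@@H]3C[C@H]2C3(C)C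
F9 | step 8 | chlorinated dispiro trione with isopropenyl on Cb | CC1(Cl)C(=O)[C@@]2(C(=O)C(C)(C)C1=O)[C@@H](C(C)=C)CC[C@@]21CC[C@@H]2C[C@H]1C2(C)C
F10 | step 8 | dispiro triketone, enol form, with isopropenyl on Cb | OC1=C(C)C(=O)[C@@]2(C(=O)C1(C)C)[C@@H](C(C)=C)CC[C@@]21CC[C@@H]2C[C@H]1C2(C)C
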